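## The problem

Labdane numbering is used throughout: C14 is the lactone CH2, C15 the lactone carbonyl, C16 the OCH2 carbon, C17 the methyl on C8 and C20 the methyl on C10.

The target is a 7-oxo-8β-hydroxy labdane whose side chain is folded twice onto the trans-decalin. C9 is the spiro atom between ring B and a tetrahydrofuran (ring C: C9, C11, C12, C13, O), and C13 is the spiro atom between ring C and a γ-lactone (ring D: C13, C14, C15, O, C16). Two fully substituted carbons therefore flank one ether oxygen. C5 and C10 come with the decalin. The axial C20 methyl can steer reagents to the α face (the 9α oxygen) and, through trans-diaxial epoxide opening, place the axial 8β hydroxyl. C13 is separated from all of them by ring C and can only be controlled through the shape of that spiro ring. Three groups are fragile: the tertiary α-ketol at C7/C8 (acyloin shift, glycol-type cleavage), the two tertiary ether C–O bonds (acid), and the β-alkoxy lactone, whose C13–O bond is expelled from a C14 enolate with loss of the C13 stereocentre. The C7/C8 oxygenation should therefore be unmasked last, and enolate chemistry avoided once ring D exists. The enabling feature is that C13 carries both C14 (CH2 next to C=O) and C16 (CH2 next to O), which are joined through C15 and the lactone oxygen. Ring D is thus a cyclobutanone (C13, C14, C15, C16) with one oxygen inserted, and that cyclobutanone is the (2+2) adduct of a ketene with a C13=C16 exocyclic enol ether on ring C. Chlorines on the ketene make it reactive enough and later decide where the oxygen is inserted.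

## Retrosynthesis

**The α-ketol (22 ⇒ 21 ⇒ 20 ⇒ 19).** The C7 carbonyl is taken back to a 7α alcohol (21), the two C14 hydrogens to chlorines (20), and the C7–O and C8–O bonds to a 7α,8α-epoxide (19). The 8β hydroxyl is then made by water attacking C8 from the β face with inversion. The neighbouring options, cis-dihydroxylation of the alkene or hydroxylation of a C7 ketone enolate, would bring oxygen to C8 from the open α face and give the wrong tertiary alcohol. Epoxide 19 has no free hydroxyl and no ketone. The forward steps must open a trisubstituted epoxide at its tertiary end in the trans-diaxial sense, remove two chlorines without forming an enolate at C14, and oxidise a secondary alcohol beside a tertiary one without C–C cleavage.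

**Ring D oxygen (19 ⇒ 17).** Removing the ring oxygen between C15 and C16, together with the epoxide oxygen, leads to the spiro dichlorocyclobutanone 17 with a Δ7 alkene. One peracid delivers both oxygens. The chlorines must still be on C14 at this point. They make the CCl2 carbon a poor migrating group, so C16 migrates. They are also the only difference between the two arms on C13: a dechlorinated cyclobutanone would carry two identical CH2–C(=O) arms and C13 would no longer be stereogenic. The alternative cut at the acyl C15–O bond would need a C13 with two differentiated arms built by separate steps.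

**Key cut (17 ⇒ 14 + 16, the latter from 15).** Cutting C13–C14 and C15–C16 removes one ring, two C–C bonds and the C13 stereocentre at once. It leaves the 18-carbon enol ether 14 and dichloroketene 16, made in the flask from trichloroacetyl chloride 15. Forming C13–C14 by enolate addition to a C13 ketone, or closing the C13–O bond by oxa-Michael addition to a butenolide, would either need base next to a β-oxygen or set C13 under thermodynamic control only. The cycloaddition builds the quaternary carbon under neutral conditions and under kinetic control. It has to be regioselective (given by enol ether polarity), face-selective on ring C, selective for the enol ether over the Δ7 alkene, and gentle enough for an acid-labile exocyclic enol ether.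

**Enol ether (14 ⇒ 13).** The C13=C16 bond is cut back to the carbonyl of spiro lactone 13. Dehydrating a methyl hemiketal instead would give the endocyclic enol ether. Methylenation of a lactone carbonyl gives the exocyclic isomer only, and 13 is a stable compound that can be stored. The forward step needs a non-basic, non-acidic ester methylenation.

**The C9 oxygen (13 ⇒ 12 ⇒ 10 ⇒ 8 ⇒ 7).** Lactone 13 is the γ-lactone of hydroxy acid 12, so lactonisation forms only the acyl C13–O bond. The C9–O bond is traced to epoxy ketone 10, in which oxygen was delivered to C9 from the α face. A Wharton transposition then exchanges the C7 carbonyl for the Δ7 alkene and leaves the tertiary allylic 9α alcohol. Direct isomerisation of an 8α,9α-epoxide of 7 was set aside: base would remove a C17 methyl hydrogen and give the exocyclic alkene, and acid invites ring contraction. The transposition is regiospecific. Epoxy ketone 10 comes from enone 8 by nucleophilic epoxidation, and 8 from the tetrasubstituted alkene 7 by allylic oxidation at C7.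

**Chiral pool (7 ⇒ 6 ⇒ 4 ⇒ 3 ⇒ 1).** Ester 7 retains C1–C13 and the four methyls of (−)-sclareol 1. The side chain is shortened twice (vinyl carbinol to methyl ketone 3, then methyl ketone 4 to acid 6 by haloform cleavage) and the 8α hydroxyl is exchanged for the Δ8(9) alkene (3 to 4). Sclareol supplies rings A and B, C5 and C10 in the correct absolute configuration, and 17 of the 20 carbons. C16 comes from the titanium reagent, and C14 and C15 from the ketene.

## Roads not taken

**Alternative 1:** The decalin is cut at C4–C5 and C9–C10. An acyclic C15 polyene β-keto ester A2 would be protonated at its terminal alkene by SnCl4 combined with one enantiomer of a binaphthol monomethyl ether. Two 6-endo closures, terminated by the β-keto ester enol, give the trans-fused keto ester A1.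
- Merits: fully synthetic, either enantiomer is available, and A1 has a C8 ketone and a C9 acyl group, so the 9α oxygen could be introduced by simple enolate oxidation. In that respect it is better than the three-step oxygen transposition used here.
- Weak points: the stereocontrol of proton-initiated cyclisations with this terminator is usually incomplete and needs a stoichiometric chiral acid. A1 still lacks C17, C12–C16, the C7 oxygen and both spiro rings, and A1 has no handle at C7.
- Comparison: the chosen plan sets against it a starting material that already contains the decalin, its two stereocentres and the C11–C13 chain. The enantioselective cyclisation would only rebuild what sclareol provides.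

**Alternative 2:** The cut is the O–C9 bond. Anodic oxidation (carbon anode, LiClO4, 2,6-lutidine, methanol) of the C8,C9 silyl enol ether A4 gives a radical cation. The C13 tertiary hydroxyl traps it at C9 in a 5-exo closure, giving the 17-nor-8-ketone A3.
- Merits: the most hindered bond of the molecule is made in one oxidative step. The C8 ketone returns ready for α'-oxygenation at C7 and methyl addition. C13 is brought in with the side chain instead of being induced, which is stronger than the chosen plan at its weakest point.
- Weak points: the C13 carbinol has two arms differing by one CH2 and must be made enantiopure and joined to the decalin. The face of attack at C9 is not guaranteed. Two silyl ethers must later be told apart to close the lactone.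
- Comparison: the C13 control is better, but the sequence is clearly longer. The chosen plan makes both C13 arms from a two-carbon reagent in one step and accepts a face-selectivity risk that can be corrected afterwards by equilibration.

**Alternative 3:** The cut is C13–C14. Rh2(OAc)4 would decompose the diazoacetate A6, and the carbenoid would insert into the C13–H bond next to the ring oxygen with retention. This closes ring D and gives the silyl ether A5, which is desilylated to 22.
- Merits: the ether oxygen activates the right C–H bond, a five-membered ring is the preferred insertion mode, and retention would make C13 secure if the C13–H stereocentre were available pure. On that condition it would be more reliable than a facial preference.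
- Weak points: the problem of C13 is only moved to the earlier construction of a 2-(hydroxymethyl)tetrahydrofuran. An acceptor-only carbenoid can also form oxonium ylides with the ring oxygen, carbonyl ylides with the C7 ketone, or insert at C12. The least selective step falls on the most elaborate intermediate, with the α-ketol already in place.
- Comparison: the chosen plan puts its risky step on a robust hydrocarbon-like intermediate and needs no diazo compound. What it gives up is the certainty of retention at C13.

Key step: step 9

Remark: commercial (−)-sclareol is taken to be (13R)-labd-14-ene-8α,13-diol, which carries the 5S,10S decalin of the target.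

## Route

Step 1
Reactants: 1 (−)-sclareol
Product: 3 8α-hydroxy-14,15-dinorlabdan-13-one, via labdane-8α,13,14,15-tetraol 2 (not isolated)
Conditions: OsO4 (cat.), NaIO4, THF/H2O, 45 °C
Reagents that add atoms: none
Why: Lemieux–Johnson dihydroxylation of the vinyl group followed by twofold periodate cleavage of the 13,14,15-triol leaves the C13 methyl ketone; the tertiary 8α alcohol and the ring stereocentres are not touched.

Step 2
Reactants: 3 8α-hydroxy-14,15-dinorlabdan-13-one
Product: 4 14,15-dinorlabd-8-en-13-one
Conditions: PPh3, I2, CH2Cl2, rt
Reagents that add atoms: none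
Why: Dehydration of the tertiary alcohol through its alkoxyphosphonium iodide; the HI formed equilibrates the alkene isomers toward the tetrasubstituted Δ8(9) alkene (Zaitsev product), as is known for 8α-hydroxy drimanes and labdanes.

Step 3
Reactants: 4 14,15-dinorlabd-8-en-13-one
Product: 6 14,15,16-trinorlabd-8-en-13-oic acid, via trichloromethyl ketone 5 (not isolated)
Conditions: NaOCl, NaOH, dioxane/H2O, 0 °C to rt; Na2SO3; HCl to pH 3
Reagents that add atoms: sodium hydroxide, [Na+].[OH-]
Why: Haloform reaction; the methyl group is chlorinated three times and hydroxide cleaves the trichloromethyl ketone, while alkaline hypochlorite is not electrophilic enough to attack the tetrasubstituted alkene.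

Step 4
Reactants: 6 14,15,16-trinorlabd-8-en-13-oic acid
Product: 7 methyl 14,15,16-trinorlabd-8-en-13-oate
Conditions: MeI, K2CO3, DMF, rt
Reagents that add atoms: iodomethane, CI
Why: Carboxylate O-alkylation; the ester prevents acid-induced lactonisation onto the alkene and interference of the free acid in the next oxidation.

Step 5
Reactants: 7 methyl 14,15,16-trinorlabd-8-en-13-oate
Product: 8 methyl 7-oxo-14,15,16-trinorlabd-8-en-13-oate
Conditions: CrO3, 3,5-dimethylpyrazole, CH2Cl2, −20 °C
Reagents that add atoms: chromium trioxide CrO3, O=[Cr](=O)=O
Why: Allylic oxidation of a ring methylene to the enone; C7 has an axial C–H aligned with the alkene π system, whereas the other allylic methylene C11 is neopentyl-like beside quaternary C10 and the C17 methyl is less reactive.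

Step 6
Reactants: 8 methyl 7-oxo-14,15,16-trinorlabd-8-en-13-oate
Product: 10 8α,9α-epoxy-7-oxo-14,15,16-trinorlabdan-13-oic acid, via methyl epoxy keto ester 9 (not isolated)
Conditions: 30% H2O2, NaOH, MeOH/H2O, 0 °C to rt; HCl to pH 4, 0 °C
Reagents that add atoms: hydrogen peroxide, OO; sodium hydroxide, [Na+].[OH-]
Why: Weitz–Scheffer epoxidation; hydroperoxide adds to C9 from the α face, anti to the axial C20 methyl, and the enolate closes the epoxide, which fixes the 9α oxygen; the methyl ester is saponified in the same alkaline medium.

Step 7
Reactants: 10 8α,9α-epoxy-7-oxo-14,15,16-trinorlabdan-13-oic acid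
Product: 13 14,15,16-trinorlabd-7-en-13,9α-olide, via epoxy hydrazone 11 (not isolated), via 9α-hydroxy acid 12 (not isolated)
Conditions: N2H4·H2O, AcOH, MeOH, 0 °C to rt; extraction at pH 5; EDC·HCl, DMAP (cat.), CH2Cl2, rt on the crude acid
Reagents that add atoms: none
Why: Wharton transposition; the hydrazone opens the epoxide at C8 and loses N2, giving the Δ7 alkene and the tertiary 9α alcohol with the C9–O bond never broken, so the configuration from step 6 is kept; carbodiimide lactonisation then closes the spiro γ-lactone without acid that could ionise the allylic alcohol.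

Step 8
Reactants: 13 14,15,16-trinorlabd-7-en-13,9α-olide
Product: 14 9α,13-epoxy-14,15-dinorlabda-7,13(16)-diene
Conditions: Cp2TiMe2, toluene, 65 °C, dark; filtration through basic alumina
Reagents that add atoms: dimethyltitanocene Cp2TiMe2, C[Ti](C)(C1C=CC=C1)C1C=CC=C1
Why: Petasis methylenation of a lactone carbonyl through titanocene methylidene; it is non-basic and gives only the exocyclic enol ether, as in the methylenation of sugar lactones.

Step 9
Reactants: 14 9α,13-epoxy-14,15-dinorlabda-7,13(16)-diene; 15 trichloroacetyl chloride
Product: 17 spiro 2,2-dichlorocyclobutanone (14,14-dichloro-9α,13-epoxy-15,16-cyclolabd-7-en-15-one), via dichloroketene 16 (not isolated)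
Conditions: Zn–Cu couple, Et2O/DME, 0 °C to rt, slow addition of 15
Reagents that add atoms: none
Why: Zn–Cu removes two chlorines from 15 and dichloroketene 16 is consumed as it forms, while DME binds ZnCl2 so that the acid-labile exocyclic enol ether is not isomerised into the ring. The electron-rich terminus C16 attacks the central carbon of the ketene and the oxocarbenium–dichloroenolate pair collapses by C13–C14 bond formation, an asynchronous (2+2) cycloaddition whose closest relatives are dichloroketene additions to exocyclic enol ethers made by methylenation of sugar lactones. The four-membered ring is closed by this cycloaddition, the second bond by 4-exo collapse of the zwitterion onto C13. Enol ether polarity alone fixes the regiochemistry: the CCl2 carbon (C14) on C13 and the carbonyl (C15) on C16. C13 is the only new stereocentre and is set by the face of ring C that the ketene uses: with the 9α oxygen axial, C13 lies below the decalin, the face turned to C10 is screened by C1 and its axial hydrogen, and the face turned to C8 meets only the vinylic methyl C17 in the plane of the Δ7 alkene, so addition syn to C8 is expected. Keeping C8 trigonal at this stage is what keeps that face open. The step also needs selectivity for the enol ether over the trisubstituted Δ7 alkene, which the much higher nucleophilicity of the enol ether secures.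

Step 10
Reactants: 17 spiro 2,2-dichlorocyclobutanone
Product: 19 14,14-dichloro-7α,8α:9α,13-diepoxylabdan-15,16-olide, via Δ7 dichlorolactone 18 (not isolated)
Conditions: mCPBA (3 equiv), NaHCO3, CH2Cl2, 0 °C to rt
Reagents that add atoms: 3-chloroperoxybenzoic acid (mCPBA), OOC(=O)c1cccc(Cl)c1
Why: Baeyer–Villiger oxidation of the strained, activated ketone with migration of the CH2 carbon C16 (the CCl2 carbon does not migrate) and retention at C13; the same peracid epoxidises the Δ7 alkene from the α face, anti to the axial C20 methyl, as in 5α-steroid 2-enes.

Step 11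
Reactants: 19 14,14-dichloro-7α,8α:9α,13-diepoxylabdan-15,16-olide
Product: 20 14,14-dichloro-9α,13-epoxy-7α,8β-dihydroxylabdan-15,16-olide
Conditions: HClO4 (cat.), THF/H2O, 0 °C to rt
Reagents that add atoms: water, O
Why: Acid-catalysed epoxide hydrolysis; water attacks the tertiary carbon C8 from the β face, the direction favoured both by charge (Markovnikov) and by the trans-diaxial rule (Fürst–Plattner), which inverts C8 and gives the axial 8β hydroxyl.

Step 12
Reactants: 20 14,14-dichloro-9α,13-epoxy-7α,8β-dihydroxylabdan-15,16-olide
Product: 21 9α,13-epoxy-7α,8β-dihydroxylabdan-15,16-olide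
Conditions: Bu3SnH, AIBN (cat.), toluene, 80 °C
Reagents that add atoms: none
Why: Radical-chain hydrodechlorination of the activated α,α-dichloro lactone; no C14 enolate is formed, so the C13 oxygen cannot be expelled, and C13 is not involved.

Step 13
Reactants: 21 9α,13-epoxy-7α,8β-dihydroxylabdan-15,16-olide
Product: 22 (13S)-9α,13-epoxy-8β-hydroxy-7-oxolabdan-15,16-olide (CNP0208728.2)
Conditions: IBX, DMSO, rt
Reagents that add atoms: none
Why: IBX oxidises the secondary 7α alcohol of a secondary/tertiary 1,2-diol to the α-ketol without glycol cleavage, under neutral conditions that leave the ketol and the β-alkoxy lactone alone; C8 is quaternary and cannot epimerise.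

## Compound list

1 | (−)-sclareol, (13R)-labd-14-ene-8α,13-diol | C[C@]12CCCC([C@@H]1CC[C@@]([C@@H]2CC[C@](C)(C=C)O)(C)O)(C)C | starting material
2 | (13R)-labdane-8α,13,14,15-tetraol (C14 epimers) | C[C@]12CCCC([C@@H]1CC[C@@]([C@@H]2CC[C@](C)(C(O)CO)O)(C)O)(C)C | intermediate
3 | 8α-hydroxy-14,15-dinorlabdan-13-one | C[C@]12CCCC([C@@H]1CC[C@@]([C@@H]2CCC(C)=O)(C)O)(C)C | intermediate
4 | 14,15-dinorlabd-8-en-13-one | CC1(C)CCC[C@@]2(C)[C@H]1CCC(C)=C2CCC(C)=O | intermediate
5 | 16,16,16-trichloro-14,15-dinorlabd-8-en-13-one | CC1(C)CCC[C@@]2(C)[C@H]1CCC(C)=C2CCC(=O)C(Cl)(Cl)Cl | intermediate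
6 | 14,15,16-trinorlabd-8-en-13-oic acid | CC1(C)CCC[C@@]2(C)[C@H]1CCC(C)=C2CCC(=O)O | intermediate
7 | methyl 14,15,16-trinorlabd-8-en-13-oate | CC1(C)CCC[C@@]2(C)[C@H]1CCC(C)=C2CCC(=O)OC | intermediate
8 | methyl 7-oxo-14,15,16-trinorlabd-8-en-13-oate | CC1(C)CCC[C@@]2(C)[C@H]1CC(=O)C(C)=C2CCC(=O)OC | intermediate
9 | methyl 8α,9α-epoxy-7-oxo-14,15,16-trinorlabdan-13-oate | CC1(C)CCC[C@@]2(C)[C@H]1CC(=O)[C@@]3(C)O[C@@]23CCC(=O)OC | intermediate
10 | 8α,9α-epoxy-7-oxo-14,15,16-trinorlabdan-13-oic acid | CC1(C)CCC[C@@]2(C)[C@H]1CC(=O)[C@@]3(C)O[C@@]23CCC(=O)O | intermediate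
11 | 8α,9α-epoxy-7-hydrazono-14,15,16-trinorlabdan-13-oic acid | CC1(C)CCC[C@@]2(C)[C@H]1CC(=NN)[C@@]3(C)O[C@@]23CCC(=O)O | intermediate
12 | 9α-hydroxy-14,15,16-trinorlabd-7-en-13-oic acid | CC1(C)CCC[C@@]2(C)[C@H]1CC=C(C)[C@]2(O)CCC(=O)O | intermediate
13 | 14,15,16-trinorlabd-7-en-13,9α-olide (spiro γ-lactone at C9, oxygen α) | CC1(C)CCC[C@@]2(C)[C@H]1CC=C(C)[C@]21CCC(=O)O1 | intermediate
14 | 9α,13-epoxy-14,15-dinorlabda-7,13(16)-diene | CC1(C)CCC[C@@]2(C)[C@H]1CC=C(C)[C@]21CCC(=C)O1 | intermediate
15 | trichloroacetyl chloride | O=C(Cl)C(Cl)(Cl)Cl | starting material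
16 | dichloroketene | O=C=C(Cl)Cl | intermediate
17 | spiro 2,2-dichlorocyclobutanone: 14,14-dichloro-9α,13-epoxy-15,16-cyclolabd-7-en-15-one, C14 on the face of ring C syn to C8 | CC1(C)CCC[C@@]2(C)[C@H]1CC=C(C)[C@]21CC[C@]2(CC(=O)C2(Cl)Cl)O1 | intermediate
18 | 14,14-dichloro-9α,13-epoxylabd-7-en-15,16-olide (C15 carbonyl, oxygen on C16) | CC1(C)CCC[C@@]2(C)[C@H]1CC=C(C)[C@]21CC[C@]2(COC(=O)C2(Cl)Cl)O1 | intermediate
19 | 14,14-dichloro-7α,8α:9α,13-diepoxylabdan-15,16-olide | CC1(C)CCC[C@@]2(C)[C@H]1C[C@H]3O[C@@]3(C)[C@]21CC[C@]2(COC(=O)C2(Cl)Cl)O1 | intermediate
20 | 14,14-dichloro-9α,13-epoxy-7α,8β-dihydroxylabdan-15,16-olide | CC1(C)CCC[C@@]2(C)[C@H]1C[C@@H](O)[C@](C)(O)[C@]21CC[C@]2(COC(=O)C2(Cl)Cl)O1 | intermediate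
21 | 9α,13-epoxy-7α,8β-dihydroxylabdan-15,16-olide | CC1(C)CCC[C@@]2(C)[C@H]1C[C@@H](O)[C@](C)(O)[C@]21CC[C@]2(COC(=O)C2)O1 | intermediate
22 | (13S)-9α,13-epoxy-8β-hydroxy-7-oxolabdan-15,16-olide, CNP0208728.2 | CC1(C)CCC[C@@]2(C)[C@H]1CC(=O)[C@](C)(O)[C@]21CC[C@]2(COC(=O)C2)O1 | target

## Step count and least certain steps

Total: 13 steps. Longest linear sequence: 13 steps from 1; 15 enters at step 9.

**Step 9 (key step).** The most likely failure is poor facial selectivity at C13, because the two faces of ring C differ only through groups on C8 and C10 that are three bonds away. A second possibility is acid-induced migration of the exocyclic double bond into ring C, or acylation at C16 without ring closure, before the ketene is trapped. Generating the ketene from dichloroacetyl chloride and Et3N removes the Lewis acid but is only a change of conditions. The fallback corrects C13 by equilibration instead of by kinetic face selection. It sets out from 14 and returns at 21.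
- The cycloaddition is run as above, and the C13-epimeric cyclobutanone F1 is separated.
- H2O2 in AcOH expands the ring without touching the alkene, giving the 13-epi dichlorolactone F2.
- Bu3SnH/AIBN gives the 13-epi Δ7 lactone F3.
- DBU in toluene opens ring C by retro-oxa-Michael reaction to the 9α-hydroxy butenolide F4. This recloses to a mixture of F3 and the natural-series Δ7 lactone F5; F3 is separated and resubmitted.
- F5 is epoxidised with mCPBA to the 7α,8α-epoxy lactone F6, and dilute HClO4 in aqueous THF gives 21.

**Step 7.** The Wharton fragmentation of a fully substituted epoxy ketone can stall at the hydrazone or divert to azine or pyrazoline formation. The tertiary allylic alcohol can also ionise during work-up. The same fallback covers a sluggish conjugate epoxidation of the hindered enone in step 6. It sets out from 7 and returns at 12.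
- Dye-sensitised photooxygenation of the Δ8(9) alkene (O2, tetraphenylporphyrin, light, CH2Cl2) is a Schenck ene reaction that delivers oxygen to C9 from the α face with shift of the double bond to C7, giving the methyl 9α-hydroperoxy ester F7.
- PPh3 reduces F7 to the methyl 9α-hydroxy ester F8.
- LiOH in aqueous THF gives 12, which is lactonised to 13 as in step 7.
- The ene regioisomer with an exocyclic C8=C17 alkene would have to be separated.

**Step 11.** Opening of the epoxide beside the fully substituted C9 may be diverted from water capture to hydride or alkyl shifts (7-ketone formation, ring contraction toward the C9 oxocarbenium) or to loss of a C17 proton. If step 10 gave some β-epoxide, Markovnikov opening would give the 8α alcohol. The fallback makes the C8–O bond by a stereoconvergent iodonium route. It sets out from 17 and returns at 22.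
- H2O2 in AcOH converts 17 into 18, now isolated.
- Woodward cis-hydroxylation (I2, AgOAc, wet AcOH) proceeds by acetate attack at C8 from the β face and acetoxonium formation on the β face. It gives the 7β-acetoxy-8β-hydroxy dichlorolactone F9.
- Bu3SnH/AIBN gives the 7β-acetoxy-8β-hydroxy lactone F10.
- K2CO3 in MeOH at 0 °C gives the 7β,8β-diol F11.
- IBX in DMSO gives 22, since the C7 configuration is lost on oxidation.

**Step 2.** Dehydration may stop at a mixture of Δ7, Δ8(17) and Δ8(9) alkenes, or the hydroxy ketone may cyclise to its six-membered enol ether instead of eliminating. The fallback moves the elimination to the acid stage. It sets out from 3 and returns at 7.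
- Haloform cleavage of 3 (NaOCl, NaOH) and acidification give the δ-lactone ambreinolide F12.
- H2SO4 in MeOH at reflux opens F12 by alkyl–oxygen cleavage, esterifies the acid and equilibrates the alkenes to 7.

## Further compounds

F1 | step 9 | C13 epimer of 17 (C14 syn to C10) | CC1(C)CCC[C@@]2(C)[C@H]1CC=C(C)[C@]21CC[C@@]2(CC(=O)C2(Cl)Cl)O1
F2 | step 9 | 13-epi-14,14-dichloro-9α,13-epoxylabd-7-en-15,16-olide | CC1(C)CCC[C@@]2(C)[C@H]1CC=C(C)[C@]21CC[C@@]2(COC(=O)C2(Cl)Cl)O1
F3 | step 9 | 13-epi-9α,13-epoxylabd-7-en-15,16-olide | CC1(C)CCC[C@@]2(C)[C@H]1CC=C(C)[C@]21CC[C@@]2(COC(=O)C2)O1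
F4 | step 9 | 9α-hydroxylabda-7,13-dien-15,16-olide (butenolide) | CC1(C)CCC[C@@]2(C)[C@H]1CC=C(C)[C@]2(O)CCC1=CC(=O)OC1
F5 | step 9 | 9α,13-epoxylabd-7-en-15,16-olide (C13 as in 22) | CC1(C)CCC[C@@]2(C)[C@H]1CC=C(C)[C@]21CC[C@]2(COC(=O)C2)O1
F6 | step 9 | 7α,8α:9α,13-diepoxylabdan-15,16-olide | CC1(C)CCC[C@@]2(C)[C@H]1C[C@H]3O[C@@]3(C)[C@]21CC[C@]2(COC(=O)C2)O1
F7 | step 7 | methyl 9α-hydroperoxy-14,15,16-trinorlabd-7-en-13-oate | CC1(C)CCC[C@@]2(C)[C@H]1CC=C(C)[C@]2(OO)CCC(=O)OC
F8 | step 7 | methyl 9α-hydroxy-14,15,16-trinorlabd-7-en-13-oate | CC1(C)CCC[C@@]2(C)[C@H]1CC=C(C)[C@]2(O)CCC(=O)OC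
F9 | step 11 | 7β-acetoxy-14,14-dichloro-9α,13-epoxy-8β-hydroxylabdan-15,16-olide | CC1(C)CCC[C@@]2(C)[C@H]1C[C@H](OC(C)=O)[C@](C)(O)[C@]21CC[C@]2(COC(=O)C2(Cl)Cl)O1
F10 | step 11 | 7β-acetoxy-9α,13-epoxy-8β-hydroxylabdan-15,16-olide | CC1(C)CCC[C@@]2(C)[C@H]1C[C@H](OC(C)=O)[C@](C)(O)[C@]21CC[C@]2(COC(=O)C2)O1
F11 | step 11 | 9α,13-epoxy-7β,8β-dihydroxylabdan-15,16-olide | CC1(C)CCC[C@@]2(C)[C@H]1C[C@H](O)[C@](C)(O)[C@]21CC[C@]2(COC(=O)C2)O1
F12 | step 2 | ambreinolide, 14,15,16-trinorlabdan-13,8α-olide | C[C@]12CCCC([C@@H]1CC[C@@]3([C@@H]2CCC(=O)O3)C)(C)C
A1 | alternative 1 | ethyl 5,5,8a-trimethyl-2-oxodecahydronaphthalene-1-carboxylate, trans-fused (8-oxo, 9β-ester) | CC1(C)CCC[C@@]2(C)[C@H]1CCC(=O)[C@@H]2C(=O)OCC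
A2 | alternative 1 | ethyl (6E)-7,11-dimethyl-3-oxododeca-6,10-dienoate | CCOC(=O)CC(=O)CC/C=C(\C)CCC=C(C)C
A3 | alternative 2 | 9α,13-epoxy-17-norlabdan-8-one 15,16-bis(tert-butyldimethylsilyl) ether | CC1(C)CCC[C@@]2(C)[C@H]1CCC(=O)[C@]21CC[C@@](CO[Si](C)(C)C(C)(C)C)(CCO[Si](C)(C)C(C)(C)C)O1
A4 | alternative 2 | 8-trimethylsilyloxy-17-norlabd-8-en-13-ol 15,16-bis(tert-butyldimethylsilyl) ether | CC1(C)CCC[C@@]2(C)[C@H]1CCC(O[Si](C)(C)C)=C2CC[C@@](O)(CO[Si](C)(C)C(C)(C)C)CCO[Si](C)(C)C(C)(C)C
A5 | alternative 3 | 8-O-trimethylsilyl ether of 22 | CC1(C)CCC[C@@]2(C)[C@H]1CC(=O)[C@](C)(O[Si](C)(C)C)[C@]21CC[C@]2(COC(=O)C2)O1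
A6 | alternative 3 | 9α,13-epoxy-7-oxo-8β-trimethylsilyloxy-14,15-dinorlabdan-16-yl diazoacetate | CC1(C)CCC[C@@]2(C)[C@H]1CC(=O)[C@](C)(O[Si](C)(C)C)[C@]21CC[C@H](COC(=O)C=[N+]=[N-])O1
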